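**Retrosynthetic overview**
- The route rests on one feature, present twice: C3 of a trans-2-aryl-2,3-dihydrobenzofuran is bonded to a resorcinol-ring carbon meta to both oxygens, and this C3–aryl bond lies in an eight-membered carbocycle that also holds a diarylmethine CH and the two central CH carbons.
- Each C3–aryl bond is cut as the addition of an arylpalladium across C2=C3 of a 2-aryl-benzofuran tethered through its C4, with formate reduction; the same reaction closes ring 1 (key step) and later ring 2.
- Ring order: benzofuran (iodocyclisation), then eight-membered ring 1 with dihydrofuran 1, then eight-membered ring 2 with dihydrofuran 2.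
- The central chain Ca–Cb–Cc–Cd is grown on the ring-1 ketone: Cb–aryl by ketone α-arylation, Cd by one-carbon homologation and aryl Grignard addition, and the last anisyl group by Friedel–Crafts capture of the ring-held cation.
- Only Ca is set by a catalyst (Rh-catalysed conjugate arylation of 5,7-dimethoxycoumarin); all other stereocentres are relayed from it. Building blocks 7 and 12 are each used twice.

Key step: step 9

Labels: the central chain is Ca(H)(anisyl)–Cb–Cc–Cd(H)(anisyl). Ca is bonded to resorcinol ring 1, Cb to C4' of benzofuran 2, Cc to C4 of benzofuran 1, Cd to resorcinol ring 2. Unprimed C2/C3 belong to (dihydro)benzofuran 1, primed to benzofuran 2.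
Assumption: (R)-Segphos is taken to give the (R)-lactone 3, the sense known for this addition to coumarins; the antipodal ligand is used if the sense proves opposite.

**Step 1**
Reactants: 1 5,7-dimethoxycoumarin; 2 4-methoxyphenylboronic acid
Product: 3 (R)-5,7-dimethoxy-4-(4-methoxyphenyl)chroman-2-one
Conditions: Rh(acac)(C2H4)2 (3 mol %), (R)-Segphos, dioxane/H2O 10:1, 60 °C
Reagents that add atoms: none
Why: Hayashi–Miyaura rhodium-catalysed asymmetric 1,4-addition of an arylboronic acid to a coumarin; the planar lactone offers an open β-carbon and the Rh–Segphos complex selects the enantioface, which sets Ca (R).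

**Step 2**
Reactants: 3 (R)-5,7-dimethoxy-4-(4-methoxyphenyl)chroman-2-one
Product: 4 (R)-3-(2-hydroxy-4,6-dimethoxyphenyl)-N-methoxy-3-(4-methoxyphenyl)-N-methylpropanamide
Conditions: MeNH(OMe)·HCl, AlMe3, CH2Cl2, 0 °C to rt
Reagents that add atoms: N,O-dimethylhydroxylamine hydrochloride, CNOC.Cl
Why: AlMe3-mediated Weinreb aminolysis of the aryl lactone (an activated ester) should open the ring without touching Ca.

**Step 3**
Reactants: 4 (R)-3-(2-hydroxy-4,6-dimethoxyphenyl)-N-methoxy-3-(4-methoxyphenyl)-N-methylpropanamide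
Product: 5 (R)-3,5-dimethoxy-2-[3-(methoxy(methyl)amino)-1-(4-methoxyphenyl)-3-oxopropyl]phenyl trifluoromethanesulfonate
Conditions: PhNTf2, Et3N, DMAP (cat.), CH2Cl2, rt
Reagents that add atoms: N-phenylbis(trifluoromethanesulfonimide), O=S(=O)(N(c1ccccc1)S(=O)(=O)C(F)(F)F)C(F)(F)F
Why: O-sulfonylation of the phenol with the mild triflimide reagent, which does not activate the Weinreb amide as triflic anhydride could.

**Step 4**
Reactants: 6 1-bromo-3,5-dimethoxybenzene
Product: 7 1-bromo-2-iodo-3,5-dimethoxybenzene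
Conditions: NIS, TFA (cat.), MeCN, rt
Reagents that add atoms: N-iodosuccinimide, O=C1CCC(=O)N1I
Why: electrophilic aromatic iodination para to one methoxy and ortho to the other (C2 and C6 are equivalent), the position between the two methoxy groups being the more hindered one.

**Step 5**
Reactants: 7 1-bromo-2-iodo-3,5-dimethoxybenzene; 8 4-ethynylanisole
Product: 9 1-bromo-3,5-dimethoxy-2-[(4-methoxyphenyl)ethynyl]benzene
Conditions: PdCl2(PPh3)2 (3 mol %), CuI (5 mol %), Et3N, THF, 40 °C
Reagents that add atoms: none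
Why: Sonogashira coupling, chemoselective for the C–I bond over the C–Br bond.

**Step 6**
Reactants: 9 1-bromo-3,5-dimethoxy-2-[(4-methoxyphenyl)ethynyl]benzene
Product: 10 4-bromo-3-iodo-6-methoxy-2-(4-methoxyphenyl)benzofuran
Conditions: I2, CH2Cl2, rt
Reagents that add atoms: iodine, II
Why: Larock iodocyclisation: the iodonium-activated alkyne is attacked 5-endo-dig by the ortho methoxy oxygen and iodide demethylates the oxonium ion, so the furan oxygen and C3a are fixed by the position of the alkyne.

**Step 7**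
Reactants: 10 4-bromo-3-iodo-6-methoxy-2-(4-methoxyphenyl)benzofuran
Product: 12 4-bromo-6-methoxy-2-(4-methoxyphenyl)benzofuran, via benzofuran-3-ylmagnesium chloride 11 (not isolated)
Conditions: iPrMgCl·LiCl, THF, −40 °C; then 1 M HCl
Reagents that add atoms: none
Why: iodine–magnesium exchange is much faster at the heteroaryl iodide than at the aryl bromide, and protonation gives the free C3–H needed for the key step.

**Step 8**
Reactants: 12 4-bromo-6-methoxy-2-(4-methoxyphenyl)benzofuran; 5 aryl triflate Weinreb amide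
Product: 14 (R)-3,5-dimethoxy-2-{3-[6-methoxy-2-(4-methoxyphenyl)benzofuran-4-yl]-1-(4-methoxyphenyl)-3-oxopropyl}phenyl trifluoromethanesulfonate, via arylmagnesium bromide 13 (not isolated)
Conditions: 12, Mg, LiCl, THF, rt; then 5, THF, 0 °C; then 1 M HCl
Reagents that add atoms: none
Why: Weinreb ketone synthesis: the aryl Grignard adds once to give a chelated adduct that collapses to the ketone only on work-up, and an aryl triflate tolerates arylmagnesium reagents at 0 °C.

**Step 9**
Reactants: 14 benzofuran-4-yl 2,2-diarylethyl ketone aryl triflate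
Product: 15 ring-1 ketone: eight-membered ring Ca–resorcinol ring 1–C3–C3a–C4–Cc(=O)–CbH2 fused to a trans-(2R,3R)-6-methoxy-2-(4-methoxyphenyl)-2,3-dihydrobenzofuran; Ca (R) bears 4-methoxyphenyl; Ca–H and C3–H anti
Conditions: Pd(OAc)2 (10 mol %), dppp (12 mol %), HCO2Na (2 equiv, solid), DMF, 90 °C, 0.005 M
Reagents that add atoms: none
Why: Zerovalent palladium (from Pd(OAc)2 and dppp) inserts into the aryl C–OTf bond, the cationic arylpalladium adds syn across C2=C3 of the benzofuran with the aryl group going to C3, and the C2 benzylic palladium, which has no syn β-hydrogen, takes up formate, loses CO2 and reductively eliminates C2–H with retention. The closest known reaction type is the intramolecular dearomative reductive Heck reaction of benzofurans and indoles, established for five- and six-membered closures and used here for a larger ring. The one ring closed is the eight-membered carbocycle, in the 8-exo-trig mode (C3 inside, C2 outside the new ring), while the furan becomes a dihydrofuran. C2 is controlled by the mechanism (syn addition, then hydride transfer with retention), which puts the two aryl groups trans; C3 is controlled by Ca through allylic strain: the Ca–H lies in the plane of resorcinol ring 1 beside the ortho methoxy group, the CH2–CO tether and the anisyl group take opposite faces of that ring, and the benzofuran, held on the tether face, receives the aryl group so that the new C3–H points to the anisyl side. The step needs this face selectivity and needs carbopalladation to outrun formate reduction of the arylpalladium; the first rests on the Ca stereocentre, the second on high dilution, sparingly soluble HCO2Na and the short aryl ketone tether from C4 that holds C3 next to palladium. The connectivity is fixed by construction, since the substrate holds one aryl electrophile and one alkene.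

**Step 10**
Reactants: 15 ring-1 ketone; 12 4-bromo-6-methoxy-2-(4-methoxyphenyl)benzofuran
Product: 17 Cb-[6-methoxy-2-(4-methoxyphenyl)benzofuran-4-yl] ring-1 ketone (Cb S; Cb–H anti to the anisyl group on Ca), via sodium enolate 16 (not isolated)
Conditions: Pd(OAc)2 (5 mol %), XPhos (10 mol %), NaOtBu (2.5 equiv), toluene, 80 °C; then AcOH, −78 °C
Reagents that add atoms: none
Why: palladium-catalysed ketone α-arylation (Buchwald–Hartwig type) at the only enolisable position; the product rests as enolate 16 and is protonated cold on the face opposite to the anisyl group on Ca, which sets Cb.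

**Step 11**
Reactants: 17 Cb-aryl ring-1 ketone
Product: 18 Cc-methylene compound (C=CH2 in place of C=O; other centres as in 17)
Conditions: Zn, CH2Br2, TiCl4, THF/CH2Cl2, 0 °C to rt
Reagents that add atoms: dibromomethane, BrCBr
Why: Takai–Lombardo methylenation, a non-basic reagent that converts hindered, enolisable aryl ketones and should leave the α-aryl centre Cb untouched.

**Step 12**
Reactants: 18 Cc-methylene compound
Product: 20 Cc-hydroxymethyl compound (CH2OH cis to the benzofuranyl group on Cb expected as the main epimer), via alkylborane 19 (not isolated)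
Conditions: BH3·THF, THF, 0 °C to rt; then NaOH, H2O2, 0 °C
Reagents that add atoms: hydrogen peroxide, OO
Why: hydroboration–oxidation of a 1,1-disubstituted alkene, with boron going to the terminal carbon and borane expected on the face away from the benzofuranyl group on Cb; the Cc configuration is corrected in step 13, so a minor epimer is carried along.

**Step 13**
Reactants: 20 Cc-hydroxymethyl compound
Product: 22 Cc-formyl compound, trans (formyl trans to the benzofuranyl group on Cb; Cc–H syn to C3–H), via cis aldehyde 21 (not isolated)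
Conditions: Dess–Martin periodinane, NaHCO3, CH2Cl2, rt; then DBU (0.2 equiv), CH2Cl2, rt
Reagents that add atoms: none
Why: Dess–Martin oxidation followed by base epimerisation of the α-aryl aldehyde through its enolate; the favoured epimer should have the formyl group trans to the vicinal aryl group and the Cc–H on the peri side next to C3–H, which is the target configuration at Cc.

**Step 14**
Reactants: 7 1-bromo-2-iodo-3,5-dimethoxybenzene; 22 trans Cc-formyl compound
Product: 24 Cd carbinol, Cc–CH(OH)–(2-bromo-4,6-dimethoxyphenyl), both carbinol epimers, via arylmagnesium chloride 23 (not isolated)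
Conditions: 7, iPrMgCl·LiCl, THF, −40 °C; then 22, LaCl3·2LiCl (0.3 equiv), −40 to 0 °C; then aq. NH4Cl
Reagents that add atoms: none
Why: Knochel iodine–magnesium exchange (iodide before bromide; the ortho-bromoaryl Grignard is stable cold) and 1,2-addition to the aldehyde, with LaCl3·2LiCl suppressing enolisation; the carbinol centre is removed in step 15.

**Step 15**
Reactants: 24 Cd carbinol
Product: 25 Cd ketone, Cc–C(=O)–(2-bromo-4,6-dimethoxyphenyl)
Conditions: Dess–Martin periodinane, NaHCO3, CH2Cl2, 0 °C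
Reagents that add atoms: none
Why: buffered Dess–Martin oxidation turns the acid-labile, electron-rich benzylic alcohol into a ketone that cannot ionise before ring 2 is closed.

**Step 16**
Reactants: 25 Cd ketone with aryl bromide
Product: 26 ring-2 ketone: second eight-membered ring Cd(=O)–resorcinol ring 2–C3'–C3a'–C4'–Cb–Cc, with trans-(2'S,3'S)-dihydrobenzofuran 2; C3'–H syn to Cb–H
Conditions: Pd(OAc)2 (10 mol %), dppp (12 mol %), HCO2Na (2 equiv, solid), DMF, 100 °C, 0.005 M
Reagents that add atoms: none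
Why: second intramolecular dearomative reductive Heck reaction (8-exo-trig, aryl bromide onto C3' of benzofuran 2, trans by syn addition and retentive hydride transfer); peri strain should keep the Cb–H beside C3' on the face away from the tether so that the new C3'–H comes out syn to Cb–H, and Cc, if it equilibrates next to the ketone, should keep the trans arrangement set in step 13.

**Step 17**
Reactants: 26 ring-2 ketone
Product: 27 ring-2 carbinol (Cd–OH, either epimer)
Conditions: LiAlH4, THF, 0 °C
Reagents that add atoms: none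
Why: hydride reduction of the hindered aryl ketone; both carbinol epimers give the same cation in step 18, and Cc is no longer enolisable.

**Step 18**
Reactants: 27 ring-2 carbinol; 28 anisole
Product: 29 decamethyl ether of the target (Cd anisyl trans to the benzofuran-1 carbon on Cc)
Conditions: 28 (20 equiv), TsOH·H2O (10 mol %), CH2Cl2, 0 °C
Reagents that add atoms: none
Why: Friedel–Crafts benzylation of anisole (para) by the o,p-dimethoxybenzylic cation; held inside ring 2, the cation cannot reach another ring of the molecule (an indane or seven-membered closure would need a meta-bridged arene), and anisole should enter on the face opposite to the aryl group on Cc, which sets Cd.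

**Step 19**
Reactants: 29 decamethyl ether
Product: 30 CNP0224452.2 (target decaphenol)
Conditions: BBr3, CH2Cl2, −78 °C to rt; then H2O
Reagents that add atoms: none
Why: Lewis acid cleavage of the ten aryl methyl ethers; no stereocentre is enolisable, and the cold addition is meant to spare the two benzylic C2–O bonds of the dihydrofurans.

**Compound list**
1 | 5,7-dimethoxycoumarin | COc1cc(OC)c2C=CC(=O)Oc2c1 | starting material
2 | 4-methoxyphenylboronic acid | COc1ccc(B(O)O)cc1 | starting material
3 | (R)-5,7-dimethoxy-4-(4-methoxyphenyl)chroman-2-one | COc1ccc(cc1)[C@H]1CC(=O)Oc2cc(OC)cc(OC)c21 | intermediate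
4 | (R)-3-(2-hydroxy-4,6-dimethoxyphenyl)-N-methoxy-3-(4-methoxyphenyl)-N-methylpropanamide | COc1ccc(cc1)[C@H](c2c(OC)cc(OC)cc2O)CC(=O)N(C)OC | intermediate
5 | (R)-aryl triflate Weinreb amide | COc1ccc(cc1)[C@H](c2c(OC)cc(OC)cc2OS(=O)(=O)C(F)(F)F)CC(=O)N(C)OC | intermediate
6 | 1-bromo-3,5-dimethoxybenzene | COc1cc(Br)cc(OC)c1 | starting material
7 | 1-bromo-2-iodo-3,5-dimethoxybenzene | COc1cc(Br)c(I)c(OC)c1 | intermediate
8 | 4-ethynylanisole | COc1ccc(C#C)cc1 | starting material
9 | 1-bromo-3,5-dimethoxy-2-[(4-methoxyphenyl)ethynyl]benzene | COc1ccc(cc1)C#Cc1c(Br)cc(OC)cc1OC | intermediate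
10 | 4-bromo-3-iodo-6-methoxy-2-(4-methoxyphenyl)benzofuran | COc1ccc(cc1)-c1oc2cc(OC)cc(Br)c2c1I | intermediate
11 | [4-bromo-6-methoxy-2-(4-methoxyphenyl)benzofuran-3-yl]magnesium chloride | COc1ccc(cc1)-c1oc2cc(OC)cc(Br)c2c1[Mg]Cl | intermediate
12 | 4-bromo-6-methoxy-2-(4-methoxyphenyl)benzofuran | COc1ccc(cc1)-c1oc2cc(OC)cc(Br)c2c1 | intermediate
13 | [6-methoxy-2-(4-methoxyphenyl)benzofuran-4-yl]magnesium bromide | COc1ccc(cc1)-c1oc2cc(OC)cc([Mg]Br)c2c1 | intermediate
14 | key-step precursor, (R)-aryl triflate benzofuran-4-yl ketone | COc1ccc(cc1)[C@H](c2c(OC)cc(OC)cc2OS(=O)(=O)C(F)(F)F)CC(=O)c2cc(OC)cc3oc(-c4ccc(OC)cc4)cc23 | intermediate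
15 | ring-1 ketone (Ca R; 2R,3R) | COc1ccc([C@@H]2c3c(OC)cc(OC)cc3[C@@H]3c4c(cc(OC)cc4C(=O)C2)O[C@H]3c2ccc(OC)cc2)cc1 | intermediate
16 | sodium enolate of 17 | COc1ccc([C@@H]2c3c(OC)cc(OC)cc3[C@@H]3c4c(cc(OC)cc4C([O-])=C2c7cc(OC)cc8oc(-c9ccc(OC)cc9)cc78)O[C@H]3c2ccc(OC)cc2)cc1.[Na+] | intermediate
17 | Cb-(benzofuran-4-yl) ring-1 ketone (Cb S) | COc1ccc([C@@H]2c3c(OC)cc(OC)cc3[C@@H]3c4c(cc(OC)cc4C(=O)[C@@H]2c7cc(OC)cc8oc(-c9ccc(OC)cc9)cc78)O[C@H]3c2ccc(OC)cc2)cc1 | intermediate
18 | Cc-methylene compound | COc1ccc([C@@H]2c3c(OC)cc(OC)cc3[C@@H]3c4c(cc(OC)cc4C(=C)[C@@H]2c7cc(OC)cc8oc(-c9ccc(OC)cc9)cc78)O[C@H]3c2ccc(OC)cc2)cc1 | intermediate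
19 | alkylborane (Cc–CH2–BH2) | COc1ccc([C@@H]2c3c(OC)cc(OC)cc3[C@@H]3c4c(cc(OC)cc4[C@H](CB)[C@@H]2c7cc(OC)cc8oc(-c9ccc(OC)cc9)cc78)O[C@H]3c2ccc(OC)cc2)cc1 | intermediate
20 | Cc-hydroxymethyl compound (main epimer) | COc1ccc([C@@H]2c3c(OC)cc(OC)cc3[C@@H]3c4c(cc(OC)cc4[C@H](CO)[C@@H]2c7cc(OC)cc8oc(-c9ccc(OC)cc9)cc78)O[C@H]3c2ccc(OC)cc2)cc1 | intermediate
21 | cis Cc-formyl compound | COc1ccc([C@@H]2c3c(OC)cc(OC)cc3[C@@H]3c4c(cc(OC)cc4[C@H](C=O)[C@@H]2c7cc(OC)cc8oc(-c9ccc(OC)cc9)cc78)O[C@H]3c2ccc(OC)cc2)cc1 | intermediate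
22 | trans Cc-formyl compound | COc1ccc([C@@H]2c3c(OC)cc(OC)cc3[C@@H]3c4c(cc(OC)cc4[C@@H](C=O)[C@@H]2c7cc(OC)cc8oc(-c9ccc(OC)cc9)cc78)O[C@H]3c2ccc(OC)cc2)cc1 | intermediate
23 | (2-bromo-4,6-dimethoxyphenyl)magnesium chloride | COc1cc(Br)c([Mg]Cl)c(OC)c1 | intermediate
24 | Cd carbinol (both epimers at Cd) | COc1ccc([C@@H]2c3c(OC)cc(OC)cc3[C@@H]3c4c(cc(OC)cc4[C@@H](C(O)c5c(OC)cc(OC)cc5Br)[C@@H]2c7cc(OC)cc8oc(-c9ccc(OC)cc9)cc78)O[C@H]3c2ccc(OC)cc2)cc1 | intermediate
25 | Cd ketone with aryl bromide | COc1ccc([C@@H]2c3c(OC)cc(OC)cc3[C@@H]3c4c(cc(OC)cc4[C@@H](C(=O)c5c(OC)cc(OC)cc5Br)[C@@H]2c7cc(OC)cc8oc(-c9ccc(OC)cc9)cc78)O[C@H]3c2ccc(OC)cc2)cc1 | intermediate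
26 | ring-2 ketone (2'S,3'S) | COc1ccc([C@@H]2c3c(OC)cc(OC)cc3[C@@H]3c4c(cc(OC)cc4[C@H]4C(=O)c5c(OC)cc(OC)cc5[C@H]5c6c(cc(OC)cc6[C@H]24)O[C@@H]5c2ccc(OC)cc2)O[C@H]3c2ccc(OC)cc2)cc1 | intermediate
27 | ring-2 carbinol (either epimer at Cd) | COc1ccc([C@@H]2c3c(OC)cc(OC)cc3[C@@H]3c4c(cc(OC)cc4[C@H]4C(O)c5c(OC)cc(OC)cc5[C@H]5c6c(cc(OC)cc6[C@H]24)O[C@@H]5c2ccc(OC)cc2)O[C@H]3c2ccc(OC)cc2)cc1 | intermediate
28 | anisole | COc1ccccc1 | starting material
29 | decamethyl ether of the target | COc1ccc([C@@H]2c3c(OC)cc(OC)cc3[C@@H]3c4c(cc(OC)cc4[C@H]4[C@H](c5ccc(OC)cc5)c5c(OC)cc(OC)cc5[C@H]5c6c(cc(OC)cc6[C@H]24)O[C@@H]5c2ccc(OC)cc2)O[C@H]3c2ccc(OC)cc2)cc1 | intermediate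
30 | CNP0224452.2 | Oc1ccc([C@@H]2c3c(O)cc(O)cc3[C@@H]3c4c(cc(O)cc4[C@H]4[C@H](c5ccc(O)cc5)c5c(O)cc(O)cc5[C@H]5c6c(cc(O)cc6[C@H]24)O[C@@H]5c2ccc(O)cc2)O[C@H]3c2ccc(O)cc2)cc1 | target

**Step count**
Total: 19 steps. Longest linear sequence: 16 steps (6 to 30 through steps 4–19).

**Steps most likely to fail**

1. Step 9. The arylpalladium may be reduced by formate, or may palladate an ortho C–H of the anisyl group on Ca, before the slow eight-membered carbopalladation; the benzofuran may also be taken on the wrong face. The fallback sets out from 5 and 10 and comes back at 15. It makes the C3–aryl bond first, between separate molecules, and closes the ring by acylation. Miyaura borylation of 5 (B2pin2, PdCl2(dppf), KOAc, dioxane, 80 °C) gives the pinacol boronate F1. Suzuki coupling of F1 with 10 at its C–I bond (Pd(OAc)2, SPhos, K3PO4, toluene/H2O, 60 °C) gives the 3-aryl-4-bromobenzofuran F2. Ionic hydrogenation (Et3SiH, TFA, CH2Cl2, 0 °C) gives the trans-dihydrobenzofuran as the (2R,3R) isomer F3 together with its (2S,3S) diastereomer F4, separable by chromatography because Ca is fixed. Bromine–lithium exchange on F3 (t-BuLi, THF, −78 °C) and Parham-type attack of the aryllithium on the Weinreb amide closes the eight-membered ketone 15.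

2. Step 16. The arylpalladium may be reduced, or may palladate the neighbouring C5–H of dihydrobenzofuran 1 (a six-membered closure), before it reaches C3'; the carbopalladation may also take the wrong face of benzofuran 2. The fallback sets out from 25 and comes back at 29. It joins the two rings as a biaryl and sets the furan stereocentres afterwards. Iodination of 25 with NIS at C3', the enol-ether-like and most nucleophilic carbon, gives the 3'-iodide F5. Intramolecular reductive biaryl coupling with zerovalent nickel (Ni(cod)2, 2,2'-bipyridine, DMF, 50 °C) gives the ring-2 ketone with an intact 2,3-diarylbenzofuran F6. LiAlH4 gives the carbinol F7, and anisole with TsOH·H2O, as in step 18, gives the anisyl compound F8. Ionic hydrogenation (Et3SiH, TFA, CH2Cl2) then reduces C2'=C3' to the trans-dihydrofuran 29, C3' being set by protonation inside the closed ring instead of by carbopalladation.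

3. Step 18. Anisole may attack the ring-held cation on the wrong face or through its ortho position, or the cation may lose the Cc proton and put Cc at stake.

**Further compounds**
F1 | step 9 | (R)-pinacol boronate from 5 | COc1ccc(cc1)[C@H](c2c(OC)cc(OC)cc2B2OC(C)(C)C(C)(C)O2)CC(=O)N(C)OC
F2 | step 9 | 3-aryl-4-bromobenzofuran Weinreb amide | COc1ccc(cc1)[C@H](c2c(OC)cc(OC)cc2-c2c(-c3ccc(OC)cc3)oc3cc(OC)cc(Br)c23)CC(=O)N(C)OC
F3 | step 9 | trans-(2R,3R)-4-bromo-2,3-dihydrobenzofuran Weinreb amide | COc1ccc(cc1)[C@H](c2c(OC)cc(OC)cc2[C@@H]2c3c(Br)cc(OC)cc3O[C@H]2c2ccc(OC)cc2)CC(=O)N(C)OC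
F4 | step 9 | trans-(2S,3S) diastereomer of F3 | COc1ccc(cc1)[C@H](c2c(OC)cc(OC)cc2[C@H]2c3c(Br)cc(OC)cc3O[C@@H]2c2ccc(OC)cc2)CC(=O)N(C)OC
F5 | step 16 | 3'-iodo derivative of 25 | COc1ccc([C@@H]2c3c(OC)cc(OC)cc3[C@@H]3c4c(cc(OC)cc4[C@@H](C(=O)c5c(OC)cc(OC)cc5Br)[C@@H]2c7cc(OC)cc8oc(-c9ccc(OC)cc9)c(I)c78)O[C@H]3c2ccc(OC)cc2)cc1
F6 | step 16 | ring-2 ketone with aromatic benzofuran 2 | COc1ccc([C@@H]2c3c(OC)cc(OC)cc3[C@@H]3c4c(cc(OC)cc4[C@H]4C(=O)c5c(OC)cc(OC)cc5-c5c6c(cc(OC)cc6[C@H]24)oc5-c2ccc(OC)cc2)O[C@H]3c2ccc(OC)cc2)cc1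
F7 | step 16 | ring-2 carbinol with aromatic benzofuran 2 (either epimer at Cd) | COc1ccc([C@@H]2c3c(OC)cc(OC)cc3[C@@H]3c4c(cc(OC)cc4[C@H]4C(O)c5c(OC)cc(OC)cc5-c5c6c(cc(OC)cc6[C@H]24)oc5-c2ccc(OC)cc2)O[C@H]3c2ccc(OC)cc2)cc1
F8 | step 16 | Cd-anisyl compound with aromatic benzofuran 2 | COc1ccc([C@@H]2c3c(OC)cc(OC)cc3[C@@H]3c4c(cc(OC)cc4[C@H]4[C@H](c5ccc(OC)cc5)c5c(OC)cc(OC)cc5-c5c6c(cc(OC)cc6[C@H]24)oc5-c2ccc(OC)cc2)O[C@H]3c2ccc(OC)cc2)cc1
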